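Remark on the chemistry: the twofold Wittig reaction should give a mixture of alkene isomers; both alkenes are saturated in the next step, so compound 8 is drawn without alkene geometry. Cross-checking the substitution patterns of rings B and C in 9, 10 and 11 against each other and against the two bromohydroxybenzaldehydes showed them to be consistent, so no structure needed correction.

## Structural features

Isoplagilin (11) has four benzene rings and no other ring: two terminal 3-methoxyphenyl rings (A and D) and two central catechol rings (B and C). Rings B and C are joined directly by the B5–C1 biaryl bond; ring A is attached to B1 and ring D to C6, each through a CH2CH2 bridge. There is no stereocentre, so none stands next to another. Only two ortho substituents flank the biaryl axis (the B4 hydroxyl and the C6 chain), so the axis should rotate freely and nothing stereochemical needs control. The fragile groups are the two catechols (B3/B4 and C3/C4), which air oxidises to ortho-quinones, especially in base. The two aryl methyl ethers must also stay intact while four phenolic hydroxyls end up free, which rules out methyl ethers as phenol protection. The real difficulty is the unsymmetrical tetra-oxygenated biaryl: ring B has its oxygens ortho and meta to the biaryl bond, ring C meta and para to it, so each half needs its own regiochemical solution. The key step exploits that one oxygen of each catechol (B4, C3) is para to the benzylic carbon of its bridge (B1, C6), as in a phenol made from a para-hydroxybenzaldehyde, and that the second oxygen (B3, C4) sits at the only free ortho position (ring B) or the less hindered one (ring C).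

## Logic of the disconnections

11 to 10 to 9. The B3–O and C4–O bonds are cut. Each lies ortho to an oxygen that is para to a bridge, so removing them leaves two plain para-alkylphenols. Only two hydroxyls then need protection instead of four, and both halves trace back to para-hydroxybenzaldehydes. The forward step must oxygenate twice with site control (B3 is the only choice on ring B; C4 must win over C2 on ring C), must leave rings A and D alone, and must pass through 10 quickly, with reduction before a quinone can meet a remaining phenol.

9 to 8. No skeletal bond is cut. Unsaturation is added to both bridges and a benzyl group to each phenol oxygen, because a single hydrogenation removes all four features. This makes 9 the direct descendant of an olefination product. The forward step must saturate two stilbene alkenes and cleave two aryl benzyl ethers without touching the two methyl ethers.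

8 to 6 and 7. Both bridge C=C bonds are cut. The two 3-methoxybenzyl units are identical and come from two equivalents of one phosphonium salt. This two-directional cut reduces 8 to a biaryl dialdehyde. The olefination must go to completion at both aldehydes, including the one ortho to the biaryl bond; alkene geometry is irrelevant.

6 to 5 and 4. The B5–C1 biaryl bond is cut, the only bond joining two halves of similar size. Boron is placed on the ring B half, because a boronate ortho to a formyl group (the reverse polarity) would be prone to protodeboronation, whereas the ortho-formyl bromide is an activated electrophile. The coupling must tolerate two free aldehydes and one ortho substituent on each partner.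

5 to 2 to 1, and 4 to 3. The C–B bond and then the O–benzyl bonds are cut. Compounds 1 and 3 are commercial and already hold the ring carbons, the oxygen, the halogen and the formyl handle in the correct relationship. The benzyl group must survive borylation, cross-coupling and ylide, and leave in the hydrogenation without a step of its own.

## Other disconnections considered

Alternative 1: Diels–Alder construction of ring C.
- Cut: C2–C3 and C4–C5 of ring C. Ring C would come from the 2-aryl-3-alkylbuta-1,3-diene A1, in which ring B is already a dibenzylated catechol carrying its bridge, and vinylene carbonate A2, a two-carbon unit bearing both oxygens.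
- Key step: thermal [4+2] cycloaddition of A1 and A2 to the racemic cis-fused cyclohexene carbonate A3. Carbonate hydrolysis, twofold alcohol oxidation with enolisation to the aromatic catechol, and hydrogenolysis would follow.
- In favour: the positions of the ring C oxygens are fixed by ring construction and not by steric bias, so on regiochemical certainty in ring C this alternative is the better plan. No free phenol ever faces a quinone. The two stereocentres of A3 vanish on aromatisation, so on stereochemical burden it is the equal of the chosen plan.
- Against: A1 is a hindered 2,3-disubstituted diene that itself needs several steps. A2 is a sluggish dienophile that would require prolonged heating well above 150 °C, where A1 may polymerise or isomerise. Three operations after the key step only restore the aromatic oxidation level.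
- Comparison: structurally it builds a ring that the chosen plan buys as an arene. Mechanistically it is a concerted suprafacial cycloaddition whose stereochemical outcome is discarded, against an oxygen transfer whose only open question is site selectivity. It would be expected to need about twelve steps against seven.

Alternative 2: twofold Ramberg–Bäcklund contraction.
- Cut: the central C–C bond of each bridge, the same bonds the chosen Wittig step forms, but with an SO2 unit between the benzylic carbons in the bis(benzyl sulfone) A4.
- Key step: twofold alpha-halogenation, 1,3-elimination to the episulfones and loss of SO2 to give the tetra-O-benzyl bis-stilbene A5. One hydrogenation would then saturate both alkenes and free all four hydroxyls.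
- In favour: all four oxygens are in place from the outset and the final step is neutral and reductive, so on handling of the sensitive catechols this alternative is the better plan. Alkene geometry is immaterial, as in the chosen plan (equal).
- Against: A4 requires twofold benzylic thioether formation and sulfur oxidation after the biaryl is assembled, so three operations do what one twofold Wittig does. Both aryl halves would have to be prepared as benzyl-protected bromocatechol aldehydes, which are not simple commercial materials. The in situ halogenation variant uses an ozone-depleting halomethane under strongly basic conditions.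
- Comparison: structurally the same bridge bonds and the same closing hydrogenation. Mechanistically an extrusion in place of an olefination, with no gain in selectivity. It would be expected to need about eleven steps against seven, in exchange for avoiding a late oxidation.

Alternative 3: aryne arylmagnesiation with oxygen trapping.
- Cut: the B5–C1 biaryl bond and the B4–O bond in one operation.
- Key step: the ring C arylmagnesium bromide A7 adds to the aryne generated from ortho-lithiated fluoroarene A6 by loss of LiF. The aryl group should enter at the carbon remote from the alkoxy group (B5), leaving the metal at B4 next to the stabilising oxygen. Trapping with a trialkyl borate and peroxide oxidation would give phenol A8. Acidic removal of the methoxymethyl group and hydrogenolysis would finish.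
- In favour: two bonds form in one flask, fully convergently, without palladium and with regiochemistry dictated electronically. On bond-forming efficiency of the key step this alternative is the better plan.
- Against: each half must carry its own bridge, so olefination and reduction are done twice on separate substrates, and on the ring C half the alkene must be reduced in the presence of an aryl bromide and benzyl ethers. A6, with its 1,3,5-pattern, needs its own synthesis. The arylmagnesium at B4 is flanked by the alkoxy group and the new ortho-substituted aryl group, so borate trapping may lose to protonation. The aryne may also be intercepted by lithiated A6.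
- Comparison: structurally it is more convergent but needs two tailor-made halves. Mechanistically it depends on three consecutive organometallic events at low temperature, against one oxygen transfer. It would be expected to need ten to twelve steps against seven.

Key step: step 7

## Route

Step 1
Reactants: 1 3-bromo-4-hydroxybenzaldehyde
Product: 2 4-(benzyloxy)-3-bromobenzaldehyde
Conditions: BnBr (1.1 equiv), K2CO3, DMF, rt
Reagents that add atoms: benzyl bromide, BrCc1ccccc1
Why: Williamson O-alkylation (SN2) of an acidic phenoxide; benzyl is chosen because it tolerates borylation, cross-coupling and ylide, leaves in the later hydrogenation, and cannot be confused with the anisole methyl ethers, while the free para-hydroxy aldehyde would be deactivated as its phenoxide in the Wittig step.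

Step 2
Reactants: 3 2-bromo-4-hydroxybenzaldehyde
Product: 4 4-(benzyloxy)-2-bromobenzaldehyde
Conditions: BnBr (1.1 equiv), K2CO3, DMF, rt
Reagents that add atoms: benzyl bromide, BrCc1ccccc1
Why: The same Williamson O-alkylation on the ring C building block; the aryl bromide and the non-enolisable aldehyde are inert to carbonate base at room temperature.

Step 3
Reactants: 2 4-(benzyloxy)-3-bromobenzaldehyde
Product: 5 4-(benzyloxy)-3-(4,4,5,5-tetramethyl-1,3,2-dioxaborolan-2-yl)benzaldehyde
Conditions: B2pin2 (1.2 equiv), PdCl2(dppf) (3 mol %), KOAc, 1,4-dioxane, 85 °C
Reagents that add atoms: bis(pinacolato)diboron, CC1(C)OB(OC1(C)C)B1OC(C)(C)C(C)(C)O1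
Why: Miyaura borylation (oxidative addition of zerovalent palladium to C–Br, acetate-assisted transmetalation with the diboron, reductive elimination); KOAc is too weak a base to start Suzuki homocoupling and the aldehyde is tolerated.

Step 4
Reactants: 5 4-(benzyloxy)-3-(4,4,5,5-tetramethyl-1,3,2-dioxaborolan-2-yl)benzaldehyde, 4 4-(benzyloxy)-2-bromobenzaldehyde
Product: 6 2',5-bis(benzyloxy)-[1,1'-biphenyl]-2,5'-dicarbaldehyde
Conditions: Pd(OAc)2 (2 mol %), SPhos (4 mol %), K3PO4, toluene/H2O, 80 °C
Reagents that add atoms: none
Why: Suzuki–Miyaura coupling forming the B5–C1 bond; bromide 4 is activated for oxidative addition by its ortho-formyl group, and the bulky electron-rich phosphine should speed transmetalation and reductive elimination of a biaryl with one ortho substituent on each ring so that coupling outruns protodeboronation, while phosphate is mild toward the aldehydes.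

Step 5
Reactants: 6 2',5-bis(benzyloxy)-[1,1'-biphenyl]-2,5'-dicarbaldehyde, 7 (3-methoxybenzyl)triphenylphosphonium chloride (2.5 equiv)
Product: 8 1-(benzyloxy)-2-[5-(benzyloxy)-2-[2-(3-methoxyphenyl)ethenyl]phenyl]-4-[2-(3-methoxyphenyl)ethenyl]benzene (mixture of E and Z isomers at both alkenes)
Conditions: KOtBu (2.6 equiv), THF, 0 °C to rt
Reagents that add atoms: none
Why: Twofold Wittig olefination with a semi-stabilised benzylic ylide; both aldehydes are non-enolisable, excess ylide drives the second olefination at the more hindered formyl group, and the E/Z mixture is of no consequence because step 6 saturates both alkenes.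

Step 6
Reactants: 8 1-(benzyloxy)-2-[5-(benzyloxy)-2-[2-(3-methoxyphenyl)ethenyl]phenyl]-4-[2-(3-methoxyphenyl)ethenyl]benzene
Product: 9 2-[5-hydroxy-2-[2-(3-methoxyphenyl)ethyl]phenyl]-4-[2-(3-methoxyphenyl)ethyl]phenol
Conditions: H2 (1 atm), 10% Pd/C, EtOAc/MeOH, rt
Reagents that add atoms: none
Why: Heterogeneous catalytic hydrogenation of the two stilbene double bonds and hydrogenolysis of the two aryl benzyl ethers in one operation; aryl methyl ethers and the arene rings are inert at one atmosphere and room temperature.

Step 7
Reactants: 9 2-[5-hydroxy-2-[2-(3-methoxyphenyl)ethyl]phenyl]-4-[2-(3-methoxyphenyl)ethyl]phenol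
Product: 11 isoplagilin, via bis(ortho-quinone) 10 (not isolated)
Conditions: IBX (2.4 equiv), DMF, 0 °C to rt, N2, dark, 9 added slowly to the oxidant; then aq. Na2S2O4 (excess), 0 °C to rt; degassed, weakly acidic work-up
Reagents that add atoms: 2-iodoxybenzoic acid (IBX), O=C1OI(=O)(O)c2ccccc12
Why: Each phenol oxygen (B4–O and C3–O) should exchange onto the pentavalent iodine of IBX to give an aryloxy-iodine species, from which an iodine-bound oxygen is delivered intramolecularly to the neighbouring ortho carbon (B3, C4) with reduction to trivalent iodine. Tautomerisation and collapse of the resulting catechol–iodine species should release the ortho-quinone and 2-iodobenzoic acid, so that 10 holds both new C–O bonds, and Na2S2O4 then reduces both quinones (and surplus oxidant) to give 11. The closest known reaction type is the regioselective IBX ortho-oxygenation of electron-rich para-alkylphenols to ortho-quinones with reduction to the catechol in the same flask. No ring is closed and no stereocentre is created. Site selectivity is set by the substrate: on ring B the other ortho position (B5) carries the aryl group, so only B3 can accept oxygen, and on ring C delivery should go to the open C4 and not to C2, which is wedged between the hydroxyl and the biaryl bond; both para positions are blocked by the bridges, so no para-quinone can form. Chemoselectivity follows from the mechanism, since rings A and D have no hydroxyl to bind iodine. Inverse addition into excess oxidant should engage both phenols together, so that a free B4 hydroxyl does not coexist with the ring C quinone and cyclise to a dibenzofuran. Prompt reduction at low temperature limits conjugate additions and quinone methide tautomerisation of 10.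

## Compound list

1 | 3-bromo-4-hydroxybenzaldehyde | O=Cc1ccc(O)c(Br)c1 | starting material
2 | 4-(benzyloxy)-3-bromobenzaldehyde | O=Cc1ccc(OCc2ccccc2)c(Br)c1 | intermediate
3 | 2-bromo-4-hydroxybenzaldehyde | O=Cc1ccc(O)cc1Br | starting material
4 | 4-(benzyloxy)-2-bromobenzaldehyde | O=Cc1ccc(OCc2ccccc2)cc1Br | intermediate
5 | 4-(benzyloxy)-3-(4,4,5,5-tetramethyl-1,3,2-dioxaborolan-2-yl)benzaldehyde | O=Cc1ccc(OCc2ccccc2)c(B2OC(C)(C)C(C)(C)O2)c1 | intermediate
6 | 2',5-bis(benzyloxy)-[1,1'-biphenyl]-2,5'-dicarbaldehyde | O=Cc1ccc(OCc2ccccc2)c(-c2cc(OCc3ccccc3)ccc2C=O)c1 | intermediate
7 | (3-methoxybenzyl)triphenylphosphonium chloride | COc1cccc(C[P+](c2ccccc2)(c2ccccc2)c2ccccc2)c1.[Cl-] | starting material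
8 | 1-(benzyloxy)-2-[5-(benzyloxy)-2-[2-(3-methoxyphenyl)ethenyl]phenyl]-4-[2-(3-methoxyphenyl)ethenyl]benzene, E/Z mixture | COc1cccc(C=Cc2ccc(OCc3ccccc3)c(-c3cc(OCc4ccccc4)ccc3C=Cc3cccc(OC)c3)c2)c1 | intermediate
9 | 2-[5-hydroxy-2-[2-(3-methoxyphenyl)ethyl]phenyl]-4-[2-(3-methoxyphenyl)ethyl]phenol | COc1cccc(CCc2ccc(O)c(-c3cc(O)ccc3CCc3cccc(OC)c3)c2)c1 | intermediate
10 | 5-[2-(3-methoxyphenyl)ethyl]-3-[6-[2-(3-methoxyphenyl)ethyl]-3,4-dioxocyclohexa-1,5-dien-1-yl]cyclohexa-3,5-diene-1,2-dione (bis(ortho-quinone), not isolated) | COc1cccc(CCC2=CC(=O)C(=O)C(C3=CC(=O)C(=O)C=C3CCc3cccc(OC)c3)=C2)c1 | intermediate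
11 | isoplagilin, 3-[4,5-dihydroxy-2-[2-(3-methoxyphenyl)ethyl]phenyl]-5-[2-(3-methoxyphenyl)ethyl]benzene-1,2-diol | COc1cccc(CCc2cc(O)c(O)c(-c3cc(O)c(O)cc3CCc3cccc(OC)c3)c2)c1 | target

## Step count and least certain steps

Total step count: 7. Longest linear sequence: 6 steps (1 to 2 to 5 to 6 to 8 to 9 to 11, steps 1, 3, 4, 5, 6 and 7).

Step 7 (key step). The most likely failures are:
- unequal oxidation rates of the two rings, which would let the free B4 hydroxyl add in conjugate fashion to the ring C quinone and close a dibenzofuran;
- partial oxygen delivery to C2 instead of C4;
- re-oxidation of the catechols by air during work-up.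

The fallback sets out from 9 and returns at 11. Magnesium-mediated ortho-formylation (MgCl2, Et3N, paraformaldehyde, THF, reflux) should install a formyl group at the same two ortho positions, giving 3-[4-formyl-5-hydroxy-2-[2-(3-methoxyphenyl)ethyl]phenyl]-2-hydroxy-5-[2-(3-methoxyphenyl)ethyl]benzaldehyde F1. A twofold Dakin oxidation (aq. H2O2, B(OH)3, THF, rt, with hydrolysis of the aryl formates) should then convert each salicylaldehyde unit into a catechol and give 11. No quinone is involved.

Step 4. Protodeboronation of the ortho-alkoxy boronate may compete with transmetalation onto the hindered arylpalladium species, and the aldehydes may suffer under aqueous base. The fallback sets out from 2 and 4 and returns at 8; it removes both boron and the aldehydes from the coupling.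
- Each bromide is first olefinated with the ylide from 7 (KOtBu, THF), giving 1-(benzyloxy)-2-bromo-4-[2-(3-methoxyphenyl)ethenyl]benzene F2 from 2 and 4-(benzyloxy)-2-bromo-1-[2-(3-methoxyphenyl)ethenyl]benzene F3 from 4.
- F3 undergoes bromine–lithium exchange (n-BuLi, THF, −78 °C) and transmetalation with ZnCl2 to [5-(benzyloxy)-2-[2-(3-methoxyphenyl)ethenyl]phenyl]zinc chloride F4.
- Negishi coupling of F4 with F2 (Pd(OAc)2, SPhos, THF, 60 °C) should give 8.

Step 5. The second olefination, at the formyl group ortho to the biaryl bond, may stall and leave mono-olefinated material, and residual phosphorus compounds may later poison the hydrogenation catalyst. The fallback sets out from 6 and returns at 8. Twofold addition of 3-methoxybenzylmagnesium chloride (THF, −78 to 0 °C) should give 1-[4-(benzyloxy)-3-[5-(benzyloxy)-2-[1-hydroxy-2-(3-methoxyphenyl)ethyl]phenyl]phenyl]-2-(3-methoxyphenyl)ethan-1-ol F5 as a diastereomer mixture of no consequence. Acid-catalysed dehydration (TsOH cat., toluene, reflux) should then give 8.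

Step 6. Hydrogenolysis may stop after the alkenes are saturated, leaving the hindered B4 benzyl ether next to the biaryl bond in place, or the catalyst may be deactivated by phosphorus residues. The fallback sets out from 8 and returns at 9. Hydrogenation is run only as far as the alkenes (H2, Pd/C, Ph2S as catalyst modifier, EtOAc, rt) to give 1-(benzyloxy)-2-[5-(benzyloxy)-2-[2-(3-methoxyphenyl)ethyl]phenyl]-4-[2-(3-methoxyphenyl)ethyl]benzene F6. Lewis-acid debenzylation (BCl3, pentamethylbenzene as cation scavenger, CH2Cl2, −78 °C) should then cleave the benzyl ethers and spare the methyl ethers, giving 9.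

## Further compounds

F1 | step 7 | 3-[4-formyl-5-hydroxy-2-[2-(3-methoxyphenyl)ethyl]phenyl]-2-hydroxy-5-[2-(3-methoxyphenyl)ethyl]benzaldehyde | COc1cccc(CCc2cc(C=O)c(O)c(-c3cc(O)c(C=O)cc3CCc3cccc(OC)c3)c2)c1
F2 | step 4 | 1-(benzyloxy)-2-bromo-4-[2-(3-methoxyphenyl)ethenyl]benzene, E/Z mixture | COc1cccc(C=Cc2ccc(OCc3ccccc3)c(Br)c2)c1
F3 | step 4 | 4-(benzyloxy)-2-bromo-1-[2-(3-methoxyphenyl)ethenyl]benzene, E/Z mixture | COc1cccc(C=Cc2ccc(OCc3ccccc3)cc2Br)c1
F4 | step 4 | [5-(benzyloxy)-2-[2-(3-methoxyphenyl)ethenyl]phenyl]zinc chloride | COc1cccc(C=Cc2ccc(OCc3ccccc3)cc2[Zn]Cl)c1
F5 | step 5 | 1-[4-(benzyloxy)-3-[5-(benzyloxy)-2-[1-hydroxy-2-(3-methoxyphenyl)ethyl]phenyl]phenyl]-2-(3-methoxyphenyl)ethan-1-ol, diastereomer mixture | COc1cccc(CC(O)c2ccc(OCc3ccccc3)c(-c3cc(OCc4ccccc4)ccc3C(O)Cc3cccc(OC)c3)c2)c1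
F6 | step 6 | 1-(benzyloxy)-2-[5-(benzyloxy)-2-[2-(3-methoxyphenyl)ethyl]phenyl]-4-[2-(3-methoxyphenyl)ethyl]benzene | COc1cccc(CCc2ccc(OCc3ccccc3)c(-c3cc(OCc4ccccc4)ccc3CCc3cccc(OC)c3)c2)c1
A1 | alternative 1 | 1,2-bis(benzyloxy)-5-[2-(3-methoxyphenyl)ethyl]-3-[5-(3-methoxyphenyl)-3-methylidenepent-1-en-2-yl]benzene | C=C(CCc1cccc(OC)c1)C(=C)c1cc(CCc2cccc(OC)c2)cc(OCc2ccccc2)c1OCc1ccccc1
A2 | alternative 1 | vinylene carbonate (1,3-dioxol-2-one) | O=c1occo1
A3 | alternative 1 | racemic cis-5-[2,3-bis(benzyloxy)-5-[2-(3-methoxyphenyl)ethyl]phenyl]-6-[2-(3-methoxyphenyl)ethyl]-3a,4,7,7a-tetrahydro-1,3-benzodioxol-2-one (one enantiomer drawn) | O=C1O[C@H]2CC(CCc3cccc(OC)c3)=C(c3cc(CCc4cccc(OC)c4)cc(OCc4ccccc4)c3OCc3ccccc3)C[C@H]2O1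
A4 | alternative 2 | 1,2-bis(benzyloxy)-3-[4,5-bis(benzyloxy)-2-[[(3-methoxyphenyl)methanesulfonyl]methyl]phenyl]-5-[[(3-methoxyphenyl)methanesulfonyl]methyl]benzene | COc1cccc(CS(=O)(=O)Cc2cc(OCc3ccccc3)c(OCc3ccccc3)c(-c3cc(OCc4ccccc4)c(OCc4ccccc4)cc3CS(=O)(=O)Cc3cccc(OC)c3)c2)c1
A5 | alternative 2 | 1,2-bis(benzyloxy)-3-[4,5-bis(benzyloxy)-2-[(E)-2-(3-methoxyphenyl)ethenyl]phenyl]-5-[(E)-2-(3-methoxyphenyl)ethenyl]benzene (E,E drawn; geometry immaterial) | COc1cccc(/C=C/c2cc(OCc3ccccc3)c(OCc3ccccc3)c(-c3cc(OCc4ccccc4)c(OCc4ccccc4)cc3/C=C/c3cccc(OC)c3)c2)c1
A6 | alternative 3 | 1-fluoro-3-(methoxymethoxy)-5-[2-(3-methoxyphenyl)ethyl]benzene | COCOc1cc(F)cc(CCc2cccc(OC)c2)c1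
A7 | alternative 3 | [4,5-bis(benzyloxy)-2-[2-(3-methoxyphenyl)ethyl]phenyl]magnesium bromide | COc1cccc(CCc2cc(OCc3ccccc3)c(OCc3ccccc3)cc2[Mg]Br)c1
A8 | alternative 3 | 2-[4,5-bis(benzyloxy)-2-[2-(3-methoxyphenyl)ethyl]phenyl]-6-(methoxymethoxy)-4-[2-(3-methoxyphenyl)ethyl]phenol | COCOc1cc(CCc2cccc(OC)c2)cc(-c2cc(OCc3ccccc3)c(OCc3ccccc3)cc2CCc2cccc(OC)c2)c1O
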